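**Assumptions**
- (2S)-Pinocembrin (1 step from nature, propolis-derived) is bought as the cheap chiral starting material. It is the only stereocenter and is never touched.
- In 5,7-dihydroxyflavanones C8 is the slightly more nucleophilic site, so the shorter arm goes on first, at C8, and the longer arm goes on the remaining C6.

**Retrosynthetic overview**
- The target is (S)-pinocembrin carrying a two-phenol arm at C8 and a three-phenol arm at C6. All Ar–CH2–Ar bonds are disconnected to o-quinone methides (o-QMs, from 2-hydroxybenzyl alcohols) plus electron-rich arene C=C bonds. This is the oxa-[4+2] key step.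
- Every arm ring is pre-blocked with Br so that only the desired para carbon is nucleophilic, and each ortho-CH2OH is carried as a CHO until needed.
- Order: (i) build arm-A alcohol 5 and arm-B alcohol 7 iteratively from 3,5-dibromosalicyl alcohol and 3-bromosalicylaldehyde; (ii) benzylate pinocembrin at C8 with 5, then at C6 with 7; (iii) hydrodebrominate once. The only ring formed in the key steps is a transient chroman hemiketal, and the flavanone ring is bought already formed.

**Step 1**
Reactants: 1 (3,5-dibromo-2-hydroxybenzaldehyde)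
Product: 2 (2,4-dibromo-6-(hydroxymethyl)phenol)
Conditions: NaBH4, MeOH, 0 °C → rt, 1 h
Reagents that add atoms: none
Why: NaBH4 reduces the aldehyde chemoselectively; the aryl bromides and phenol are untouched; no stereocenter is formed.

**Step 2**
Reactants: 2; 3 (3-bromo-2-hydroxybenzaldehyde, 3 equiv)
Product: 4 (3-bromo-5-(3,5-dibromo-2-hydroxybenzyl)-2-hydroxybenzaldehyde)
Conditions: p-TsOH·H2O (10 mol %), HFIP, 60 °C, 12 h
Reagents that add atoms: none
Why: Acid in HFIP ionises 2 to the o-QM, a 4π heterodiene that adds to C5 of 3 in an asynchronous inverse-demand oxa-[4+2]/re-aromatisation, which is net hydroxybenzylation. C5 is the only free activated position of 3 (C3 is Br, C1 is CHO), and 2 cannot self-condense because its activated positions carry Br. No stereocenter is formed.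

**Step 3**
Reactants: 4
Product: 5 (2-bromo-4-(3,5-dibromo-2-hydroxybenzyl)-6-(hydroxymethyl)phenol, the arm-A o-QM precursor)
Conditions: NaBH4, MeOH, 0 °C, 1 h
Reagents that add atoms: none
Why: Chemoselective aldehyde reduction unmasks the o-QM precursor.

**Step 4**
Reactants: 5; 3 (3 equiv)
Product: 6 (3-bromo-5-[3-bromo-5-(3,5-dibromo-2-hydroxybenzyl)-2-hydroxybenzyl]-2-hydroxybenzaldehyde)
Conditions: p-TsOH·H2O (10 mol %), HFIP, 60 °C, 16 h
Reagents that add atoms: none
Why: The same o-QM [4+2]/re-aromatisation chemistry. 5 has no free nucleophilic ring position, because both of its rings are Br-blocked, so it cannot oligomerise and only 3 reacts, at C5.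

**Step 5**
Reactants: 6
Product: 7 (2-bromo-4-[3-bromo-5-(3,5-dibromo-2-hydroxybenzyl)-2-hydroxybenzyl]-6-(hydroxymethyl)phenol, the arm-B o-QM precursor)
Conditions: NaBH4, MeOH, 0 °C, 1 h
Reagents that add atoms: none
Why: Chemoselective aldehyde reduction.

**Step 6**
Reactants: 8 ((2S)-pinocembrin); 5 (1.1 equiv)
Product: 9 ((2S)-8-[3-bromo-5-(3,5-dibromo-2-hydroxybenzyl)-2-hydroxybenzyl]-5,7-dihydroxy-2-phenylchroman-4-one)
Conditions: p-TsOH·H2O (10 mol %), HFIP, 50 °C, 8 h; chromatograph off the 6-isomer and the bis-adduct
Reagents that add atoms: none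
Why: The o-QM from 5 adds to the phloroglucinol-type C=C of the A ring (oxa-[4+2], then hemiketal opening to the diarylmethane). Pinocembrin is the only nucleophilic arene present. Mild acid leaves C2 intact, because base-induced retro-oxa-Michael ring opening is what racemises flavanones, so the stereocenter is retained.

**Step 7**
Reactants: 9; 7 (2.5 equiv)
Product: 10 (6,8-bis-benzylated hepta-bromo pinocembrin)
Conditions: p-TsOH·H2O (10 mol %), HFIP, 70 °C (sealed tube), 24 h
Reagents that add atoms: none
Why: The o-QM from 7 adds at C6, the only remaining nucleophilic site. The arm rings are fully blocked, so no side oligomerisation occurs. C2 is retained under the acidic conditions.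

**Step 8**
Reactants: 10
Product: 11 (Sarmentosumin D)
Conditions: H2 (1 atm), 10% Pd/C, NaHCO3 (10 equiv), THF/MeOH, rt, 6 h
Reagents that add atoms: none (H2 adds only hydrogen)
Why: Pd-catalysed hydrodebromination removes all seven aryl bromides; NaHCO3 neutralises the HBr. The phenols, the flavanone ketone and the benzylic C2–O bond survive 1 atm H2 at rt, and the weak base avoids ring-opening and racemisation.

**Checks**
- Atoms balance at every coupling (acid + acid → product + H2O).
- Debrominating 10 gives exactly the target SMILES: arm A at C8 next to O1, arm B at C6, and (S) at C2.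
- The C2 stereocenter is only ever in the unchanged pinocembrin-derived fragment.

**Compound list**
1 | 3,5-dibromo-2-hydroxybenzaldehyde | O=Cc1cc(Br)cc(Br)c1O | starting material
2 | 2,4-dibromo-6-(hydroxymethyl)phenol | OCc1cc(Br)cc(Br)c1O | intermediate
3 | 3-bromo-2-hydroxybenzaldehyde | O=Cc1cccc(Br)c1O | starting material
4 | 3-bromo-5-(3,5-dibromo-2-hydroxybenzyl)-2-hydroxybenzaldehyde | O=Cc1cc(Cc2cc(Br)cc(Br)c2O)cc(Br)c1O | intermediate
5 | arm-A alcohol | OCc1cc(Cc2cc(Br)cc(Br)c2O)cc(Br)c1O | intermediate
6 | arm-B aldehyde | O=Cc1cc(Cc2cc(Cc3cc(Br)cc(Br)c3O)cc(Br)c2O)cc(Br)c1O | intermediate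
7 | arm-B alcohol | OCc1cc(Cc2cc(Cc3cc(Br)cc(Br)c3O)cc(Br)c2O)cc(Br)c1O | intermediate
8 | (2S)-pinocembrin | O=C1C[C@@H](c2ccccc2)Oc2cc(O)cc(O)c21 | starting material
9 | C8-arm-A pinocembrin | O=C1C[C@@H](c2ccccc2)Oc2c(Cc3cc(Cc4cc(Br)cc(Br)c4O)cc(Br)c3O)c(O)cc(O)c21 | intermediate
10 | 6,8-bis-arm hepta-bromo pinocembrin | O=C1C[C@@H](c2ccccc2)Oc2c(Cc3cc(Cc4cc(Br)cc(Br)c4O)cc(Br)c3O)c(O)c(Cc3cc(Cc4cc(Cc5cc(Br)cc(Br)c5O)cc(Br)c4O)cc(Br)c3O)c(O)c21 | intermediate
11 | Sarmentosumin D | O=C1C[C@@H](c2ccccc2)Oc2c(Cc3cc(Cc4ccccc4O)ccc3O)c(O)c(Cc3cc(Cc4cc(Cc5ccccc5O)ccc4O)ccc3O)c(O)c21 | target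

**Totals:** 8 steps total; longest linear sequence 7 (1 → 2 → 4 → 5 → 6 → 7 → 10 → 11, i.e. steps 1, 2, 3, 4, 5, 7, 8).

**Three steps most likely to fail**
1. **Steps 2 and 4 (o-QM coupling of electron-poor partners).** Both the dibromo o-QM and the aldehyde-bearing nucleophile are deactivated. Fallback: form the diarylmethane by para-selective Friedel–Crafts acylation of the Br-blocked phenol with a 3,5-dibromosalicyloyl chloride, then reduce the ketone (Et3SiH, TFA), instead of using an o-QM.
2. **Step 6 (C8 versus C6 selectivity and over-alkylation).** If C8 is not the preferred site, the wrong regioisomer predominates. Fallback: reverse the polarity. Make 8-(dimethylaminomethyl)pinocembrin by an 8-selective Mannich reaction, heat it to generate the core-based o-QM, and trap it with the para-free, Br-blocked arm-A phenol.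
3. **Step 7 (hindered C6 benzylation by the large arm B).** The hindered o-QM may add poorly or cost stereochemical integrity at prolonged heating. Fallback: grow arm B on the core. Attach 3-bromo-2-hydroxybenzyl alcohol at C6, then couple alcohol 5 at the para carbon of that ring.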